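## Structural features

Atom labels (C1–C28, O3, O26 and so on) follow the order of the atoms in the SMILES string of the target; compound numbers are bare numbers. Epoxytwinol A (19) is a C2-symmetric heptacycle built around an eight-membered carbocycle, C4–C5=C6–C14–C15–C16=C17–C25, whose two tetrasubstituted alkenes are each shared with a six-membered ring (ring A: C5, C6, C7, C9, C11, C12; ring B: C16, C17, C18, C20, C22, C23). Two 3,6-dihydro-2H-pyran rings (C2–O3–C4–C5=C6–C14 and C27–O26–C25–C17=C16–C15) bridge the carbocycle across these alkenes, so C4, C14, C15 and C25 are bridgeheads and the core is the head-to-head [4+4] dimer of a 2-methyl-2H-pyran. Six contiguous stereocentres lie on the cage (C2–C14–C15–C27 and C4–C25, with C14/C15 trans and C4/C25 trans on the carbocycle), and each of rings A and B carries three more: a cis epoxide (C9/C11, C20/C22) on the ring face that bears the O–CH(CH3) bridge of its own pyran, and a carbinol (C12, C18) whose hydroxyl is anti to the epoxide, twelve in all. Fragile are the epoxy enone and γ-hydroxy enone units (base, nucleophiles, reductants) and the benzylic ether carbons C4 and C25 (acid, one-electron oxidants). The real difficulty is the cage: a C14–C15 bond between two tertiary carbons inside a medium ring, flanked by four further stereocentres, to be made as one enantiomer with no stereocentre to start from. The key step exploits that, with rings A and B written as benzene rings, the carbocycle and its two six-membered rings are exactly dibenzo[a,e]cyclooctatetraene, that C14 and C15 are the two carbons of one of its alkenes, and that each carries a two-carbon C–O arm (C2–C1 and C27–C28), which the planar dianion of the hydrocarbon can take up as two acyl groups.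

## Logic of the disconnections

19 to 18. The C12–H and C18–H bonds are cut, so the two carbinols become carbonyl groups. Each six-membered ring of 18 is then an epoxy enedione, one oxidation step from an arene, and two stereocentres disappear. The forward step must choose C12 over C7 and C18 over C23, deliver hydride on the epoxide face and stop at one carbonyl per ring.

18 to 17. The four epoxide C–O bonds (O10 to C9 and C11, O21 to C20 and C22) are cut, because an epoxy enedione arises from a quinone by nucleophilic epoxidation of its less substituted alkene. Four stereocentres go, and all that remain sit on the cage. The forward step needs facial selection on both rings from the cage alone.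

17 to 16. No skeletal bond is cut; the four carbonyl oxygens are exchanged for methoxy groups and rings A and B become aromatic. This makes the cage robust and reveals the dibenzo-fused carbocycle, and it postpones every base- and nucleophile-sensitive group to the last three steps. The forward oxidative demethylation must spare the benzylic ether bridges.

16 to 14 (through 15). The O3–C4 and O26–C25 bonds are cut. Both oxygens sit on a chain that is 1,4 across an arene from C4 or C25, and these two carbons then form a cis alkene, so both ether rings can be closed across one double bond. Two rings and two stereocentres go, and the configuration of C4 and C25 is dictated by C14 and C15 because each bridge can span only one face. The forward step must add two tethered hydroxyls trans across a cis alkene: one anti addition, then one substitution with retention through a benzylic cation.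

14 to 11. The C2–H and C27–H bonds are cut (carbinols to methyl ketones). In 11 the centres C14 and C15 are epimerisable, so one catalyst-controlled reduction can set C2 and C27 and, by dynamic kinetic resolution, C14 and C15. Four stereocentres collapse into a racemic, equilibrating diketone. The forward step needs epimerisation faster than reduction and a matched pairing of catalyst and α-carbon.

11 to 6 and 7. The C14–C2 and C15–C27 bonds are cut. They attach the only carbons that a dibenzo[a,e]cyclooctatetraene does not contain, on vicinal carbons of one alkene; two-electron reduction inverts the polarity of these carbons towards an acyl donor. The whole carbon skeleton then comes from an achiral, symmetric hydrocarbon and two molecules of a two-carbon amide. The forward step needs vicinal double acylation without over-addition, proton transfer or electron transfer to the acyl donor.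

6 to 4 (through 5). The two alkene π bonds of 6 are removed. Benzylic bromination and dehydrobromination of the saturated bridges restore them. The forward steps need one bromine per bridge and no ring bromination.

4 to 3. The two CH2–CH2 bonds are cut, which divides the molecule into two identical halves; each half is one molecule of 3, so the forward step consumes two molecules of 3 for every molecule of 4. Because 3 is symmetric, only one constitution of the dimer can form. The forward step needs cyclodimerisation in preference to oligomerisation.

3 to 2 to 1. The C–Br bonds and then the O–CH3 bonds are cut, back to commercially available 1. The forward bromination needs benzylic rather than nuclear attack.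

## Other disconnections considered

Alternative 1: The cut removes O8 with O13 and O24 with O19, tracing the ketone and carbinol oxygens of each ring to one molecule of dioxygen. Forward, tetraphenylporphyrin-sensitised singlet oxygen would add [4+2] to the dienes C7=C6–C5=C12 and C18=C17–C16=C23 of the bis(arene oxide) A2, anti to each epoxide, to give the bis(endoperoxide) A3. Base would then remove one bridgehead hydrogen per ring and open the O–O bond (Kornblum–DeLaMare) to give 19.
- In its favour: the anti relationship of carbinol and epoxide follows from one mechanistic event, no protecting group is carried, and the whole oxidation pattern arrives in two operations.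
- Against it here: A2 is a pair of benzene oxides, which equilibrate with oxepins and isomerise to phenols with traces of acid. A2 would have to be made from the oxygen-free dibenzo cage A1 by Birch reduction, face-selective epoxidation, bromination and double dehydrobromination, and A1 still needs a cage-forming sequence like the one chosen. The rearrangement must remove hydrogen at C7 and C23 and not at C12 and C18, for which the substrate offers no clear bias.
- Comparison: on the relative configuration of C12 and C18 this alternative is the better plan. On facial selection of the epoxide it is the equal, since it uses the same cage bias earlier. On stability of intermediates, regiocontrol of the last step and step economy the chosen plan is ahead, because its aromatic rings carry the quinone oxidation level from the start.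

Alternative 2: The cut is the C14–C15 bond. Forward, the bis(isochroman-3-one) A4, already joined through C4–C25, would be deprotonated twice with LiN(SiMe3)2 and the bis-enolate oxidised with Cu(OTf)2 or I2. The two benzylic α-carbons would couple, closing the carbocycle and the eight-membered dioxocane in one bond to give the bis-lactone A5.
- In its favour: oxidative coupling of ester enolates is a known reaction type, which the chosen key step is not. The configuration at C14/C15 is forced by the tether. C4 and C25 are the carbons of a hydrobenzoin-type diol, for which asymmetric dihydroxylation of an (E)-alkene is a dependable source of absolute configuration, so no dynamic kinetic resolution is needed.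
- Against it here: the coupling must close a strained cage in competition with intermolecular coupling. A5 has lactone carbonyls where the target has CH–CH3; methyl addition and reduction of the lactol through an oxocarbenium ion would be expected to bring hydride in from the open, convex side and so leave the methyl groups pointing towards the other half, the epimer of the natural arrangement at C2 and C27. Each arene carries one oxygen only, so a phenol-to-quinone oxidation must precede the same last three steps.
- Comparison: the alternative is the better on precedent for its key step and on the source of absolute configuration, and the equal on the endgame. It is the poorer on step economy and on C2/C27, which the chosen plan builds, methyl groups included, in the key step and sets in the next.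

Alternative 3: The cut removes O8 with O10 and O24 with O21. Forward, whole cells expressing a Rieske non-haem iron arene dioxygenase (toluene, naphthalene or biphenyl dioxygenase type) would add dioxygen cis across C7–C9 and C22–C23 of A1 to give the bis(cis-dihydrodiol) A7.
- In its favour: dearomatisation in water without protecting groups, enantio- and face-selective by the enzyme. A1 would derive from dibenzo[a,e]cyclooctatetraene A6, which is commercially available, so the five steps that lead to 6 would fall away. On front-end step count and oxidation-state economy this alternative is the better plan.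
- Against it here: these enzymes act best on small mono- and bicyclic arenes. Here one would have to accept a rigid polycyclic ortho-disubstituted benzene twice, choosing C7–C9 over C11–C12 and one face. A7 has no oxygen at C12 and C18, and turning each dienediol into the keto epoxy carbinol takes selective oxidation at C7, epoxidation of C11=C12 anti to the diol and a Payne-type epoxide migration, on intermediates that lose water to phenols easily.
- Comparison: the alternative is the equal in that the same cage-forming chemistry is still needed, and the better in mildness. It is the poorer in predictability of its key step and in the number of operations after it (about five against three).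

Key step: step 6

Remarks on the chemistry:
- Structures: 6 and 11 map atom for atom onto 19, and the (5S,6S) form of 11 is the one 19 requires (C14 and C15 are both S).
- Catalyst: the enantiomer of RuCl(TsDPEN)(p-cymene) that gives (R)-carbinols from the branched methyl ketones of 11 is used in step 7.
- Stoichiometry: step 3 is a cyclodimerisation, so two molecules of 3 and four equivalents of lithium give one molecule of 4 and four of lithium bromide. Step 6 takes up two molecules of 7 per molecule of 6.
- Design points: all four oxygens stay as methyl ethers, because a symmetric monomer is needed for the dimerisation and methyl ethers survive radical bromination, lithium metal and KOtBu. Excess lithium is filtered off before 7 is added. An iodonium source is used in step 8, because a bromonium source would brominate the dimethoxybenzene rings. PhCF3 replaces CCl4, and transfer hydrogenation avoids pressurised hydrogen.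
- Locants: positions 5 and 6 of the dibenzocyclooctene names are C14 and C15, and positions 11 and 12 are C25 and C4.

## Route

Step 1
Reactants: 1 2,3-dimethylhydroquinone
Product: 2 1,4-dimethoxy-2,3-dimethylbenzene
Conditions: MeI (2.5 equiv), K2CO3 (3 equiv), acetone, reflux, N2
Reagents that add atoms: iodomethane, CI
Why: Twofold Williamson ether synthesis; the degassed medium keeps the electron-rich phenolate from air oxidation to the quinone.

Step 2
Reactants: 2 1,4-dimethoxy-2,3-dimethylbenzene
Product: 3 2,3-bis(bromomethyl)-1,4-dimethoxybenzene
Conditions: N-bromosuccinimide (2.1 equiv), AIBN (cat.), PhCF3, 80 °C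
Reagents that add atoms: N-bromosuccinimide, O=C1CCC(=O)N1Br
Why: Wohl–Ziegler radical bromination; the non-polar medium and radical initiation favour the benzylic methyl groups over the ring, and the second bromine enters the other methyl group because a bromomethyl C–H is deactivated towards hydrogen abstraction.

Step 3
Reactants: 3 2,3-bis(bromomethyl)-1,4-dimethoxybenzene (two molecules are joined per molecule of product)
Product: 4 1,4,7,10-tetramethoxy-5,6,11,12-tetrahydrodibenzo[a,e]cyclooctene
Conditions: Li granules (2.5 equiv per 3), THF, reflux, slow addition of 3, Ar
Reagents that add atoms: second molecule of the dibromide 3 (the step is a cyclodimerisation), COc1ccc(OC)c(CBr)c1CBr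
Why: Wurtz-type reductive cyclodimerisation, as used for unsubstituted α,α'-dibromo-o-xylene: two molecules of 3 and four equivalents of lithium give one molecule of 4 and four of LiBr, a benzylic lithium formed from one molecule displacing bromide of the other before a second metalation–displacement closes the eight-membered ring. Slow addition keeps the open dimer dilute, and the symmetric substitution of 3 allows only one constitution.

Step 4
Reactants: 4 1,4,7,10-tetramethoxy-5,6,11,12-tetrahydrodibenzo[a,e]cyclooctene
Product: 5 5,11-dibromo-1,4,7,10-tetramethoxy-5,6,11,12-tetrahydrodibenzo[a,e]cyclooctene (diastereomer mixture, used crude)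
Conditions: N-bromosuccinimide (2.05 equiv), AIBN (cat.), PhCF3, 80 °C
Reagents that add atoms: N-bromosuccinimide, O=C1CCC(=O)N1Br
Why: Wohl–Ziegler bromination of the benzylic CH2 groups; once one carbon of a bridge is brominated its neighbour is deactivated, so the second bromine goes to the other bridge. Every isomer with one bromine per bridge converges in step 5.

Step 5
Reactants: 5 5,11-dibromo-1,4,7,10-tetramethoxy-5,6,11,12-tetrahydrodibenzo[a,e]cyclooctene
Product: 6 1,4,7,10-tetramethoxydibenzo[a,e]cyclooctatetraene
Conditions: KOtBu (4 equiv), THF, 0 °C to rt
Reagents that add atoms: none
Why: Twofold E2 dehydrobromination; within the eight-membered ring each bridge can only give the cis alkene, so the tub-shaped tetraene results.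

Step 6
Reactants: 6 1,4,7,10-tetramethoxydibenzo[a,e]cyclooctatetraene; 7 N-methoxy-N-methylacetamide
Product: 11 rac-trans-5,6-diacetyl-1,4,7,10-tetramethoxy-5,6-dihydrodibenzo[a,e]cyclooctene, via dilithium dianion 8 (not isolated), via monoadduct benzylic anion 9 (not isolated), via dilithium bis(hemiaminal alkoxide) 10 (not isolated)
Conditions: Li granules (excess), THF, 20 °C, ultrasound, Ar; cannula filtration from the metal; 7 (2.4 equiv), THF, −78 to −20 °C; sat. aq. NH4Cl
Reagents that add atoms: none
Why: Proposed new method: two single-electron transfers from lithium turn the tub-shaped 6 into the planar, aromatic ten-π-electron dianion 8, whose charge sits on the four former alkene carbons and whose lithium ions are held by the flanking methoxy groups; one of these carbons (C14) attacks the carbonyl of 7 to give a chelated tetrahedral adduct and the benzylic anion 9, and the neighbouring anionic carbon C15 takes the second acyl donor to give 10, which collapses to the ketone only on aqueous work-up (the logic of the Weinreb ketone synthesis). The closest known reactions are protonation, alkylation and silylation of the dibenzo[a,e]cyclooctatetraene dianion at its 5,6-positions and carboxylation of the cyclooctatetraene dianion; acylation by an amide has not been shown for this class of dianion. No ring is closed; the bonds C14–C2 and C15–C27 are formed. The new stereocentres C14 and C15 are set relative to each other by approach of the second acyl donor anti to the bulky adduct at C14, which also gives the more stable trans isomer; their absolute configuration is not controlled here and is settled in step 7, where both centres equilibrate. The step needs vicinal regiochemistry, which is secured because only attack at C15 leaves both benzene rings aromatic (attack at C4 would leave ring B as an ortho-quinodimethane), and it needs single addition at each carbon, which the stable lithium-chelated adduct secures. The metal is removed before 7 is added so that neither 7 nor the adducts are reduced.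

Step 7
Reactants: 11 rac-trans-5,6-diacetyl-1,4,7,10-tetramethoxy-5,6-dihydrodibenzo[a,e]cyclooctene
Product: 14 (5S,6S)-5,6-bis[(1R)-1-hydroxyethyl]-1,4,7,10-tetramethoxy-5,6-dihydrodibenzo[a,e]cyclooctene, via meso cis-diacetyl isomer 12 (not isolated), via monoreduced hydroxy ketone 13 (not isolated)
Conditions: RuCl(TsDPEN)(p-cymene) (5 mol %; ligand enantiomer chosen to deliver the (R)-carbinols), HCO2H (6 equiv), DBU (8 equiv), MeCN, 40 °C
Reagents that add atoms: none
Why: Noyori–Ikariya asymmetric transfer hydrogenation under epimerising conditions, a dynamic kinetic resolution of α-aryl ketones: DBU equilibrates C14 and C15 through the enols, so the mirror-image half of 11 reaches the reactive form by way of 12, while the ruthenium hydride adds to the Si face of each carbonyl to give the (R)-carbinol. In the matched pairing the aryl group on the α-carbon lies anti to the incoming hydride (Felkin–Anh), which couples an (R)-carbinol to an (S)-configured α-carbon; after the first reduction (13) C14 is fixed and only C15 can still epimerise before the second, again matched, reduction. The cis alkene is untouched because this catalyst reduces only polar C=O bonds.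

Step 8
Reactants: 14 (5S,6S)-5,6-bis[(1R)-1-hydroxyethyl]-1,4,7,10-tetramethoxy-5,6-dihydrodibenzo[a,e]cyclooctene
Product: 16 C2-symmetric tetramethoxy dibenzo cage (two 5,8-dimethoxy-3-methylisochroman units joined C1–C1' and C4–C4'; 2R,4S,14S,15S,25S,27R in target labels), via iodo ether 15 (not isolated)
Conditions: N-iodosuccinimide (1.0 equiv), CH2Cl2, −20 °C; then AgOTf (1.2 equiv), 2,6-di-tert-butyl-4-methylpyridine (1.5 equiv), −40 to 0 °C
Reagents that add atoms: none
Why: Iodoetherification followed by silver-assisted SN1 etherification: the iodonium ion on one face of C4=C25 is opened in a 6-exo closure by the hydroxyl that sits on the opposite face (the two faces and the two hydroxyls are equivalent by C2 symmetry), leaving iodine at C25 trans to O3. AgOTf then ionises this benzylic iodide to a cation stabilised by the ortho-methoxy ring B, and O26 can reach it only from the face fixed by C15, so C4 and C25 end up trans with the configuration of the target. N-iodosuccinimide without acid is chosen because it should leave the dimethoxybenzene rings alone.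

Step 9
Reactants: 16 C2-symmetric tetramethoxy dibenzo cage
Product: 17 cage bis(p-benzoquinone) (C7, C12, C18 and C23 as carbonyl carbons)
Conditions: (NH4)2Ce(NO3)6 (5 equiv), MeCN/H2O (2:1), 0 °C
Reagents that add atoms: water, O
Why: Oxidative demethylation of the two hydroquinone dimethyl ether rings by tetravalent cerium, the usual passage from 5,8-dimethoxyisochromans to isochromanquinones; water supplies the quinone oxygens and the methyl groups leave as methanol. Trapping of each arene radical cation by water at 0 °C should outrun fragmentation of the benzylic C4–C25 bond, and no stereocentre is touched.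

Step 10
Reactants: 17 cage bis(p-benzoquinone)
Product: 18 cage bis(epoxyquinone) (cis epoxides at C9/C11 and C20/C22, each on the ring face that carries the O–CH(CH3) bridge of its own pyran)
Conditions: 30% aq. H2O2 (6 equiv), NaHCO3, THF/H2O, 0 °C
Reagents that add atoms: hydrogen peroxide, OO
Why: Weitz–Scheffer nucleophilic epoxidation: hydroperoxide adds to the unsubstituted, electron-poor C9=C11 and C20=C22 bonds and not to the tetrasubstituted C5=C6 and C16=C17 bonds. Each ring should be attacked on its convex face, the one flanked by its own two-atom O–CH(CH3) bridge, because the other face lies over the O–CH(CH3) unit of the opposite half (O26–C27 under ring A, O3–C2 under ring B); this sets C9, C11, C20 and C22. The γ-hydrogens at C4, C14, C15 and C25 are bridgehead hydrogens, so mild base should not tautomerise the quinones.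

Step 11
Reactants: 18 cage bis(epoxyquinone)
Product: 19 epoxytwinol A
Conditions: i-Bu2AlH (2.2 equiv), THF, −78 °C; aq. potassium sodium tartrate
Reagents that add atoms: none
Why: 1,2-Reduction of an epoxy enedione by a dialkylaluminium hydride at low temperature; aluminium bound to the ether oxygen O3 (β to C12=O) and the open convex face direct hydride to C12 from the epoxide side, whereas C7=O is screened on that face by the C1 methyl group and on the other by C27–H, and likewise C18 is preferred over C23. Hydride delivery on the face of the epoxide oxygen gives the hydroxyl anti to the epoxide, and the resulting γ-hydroxy enone is less electrophilic than the enedione, which should stop the reduction at one carbonyl per ring.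

## Compound list

1 | 2,3-dimethylhydroquinone | Cc1c(O)ccc(O)c1C | starting material
2 | 1,4-dimethoxy-2,3-dimethylbenzene | COc1ccc(OC)c(C)c1C | intermediate
3 | 2,3-bis(bromomethyl)-1,4-dimethoxybenzene | COc1ccc(OC)c(CBr)c1CBr | intermediate
4 | 1,4,7,10-tetramethoxy-5,6,11,12-tetrahydrodibenzo[a,e]cyclooctene | COc1ccc(OC)c2c1CCc1c(OC)ccc(OC)c1CC2 | intermediate
5 | 5,11-dibromo-1,4,7,10-tetramethoxy-5,6,11,12-tetrahydrodibenzo[a,e]cyclooctene (cis/trans mixture) | COc1ccc(OC)c2c1C(Br)Cc1c(OC)ccc(OC)c1C(Br)C2 | intermediate
6 | 1,4,7,10-tetramethoxydibenzo[a,e]cyclooctatetraene | COc1ccc(OC)c2c1/C=C\c1c(OC)ccc(OC)c1/C=C\2 | intermediate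
7 | N-methoxy-N-methylacetamide | CC(=O)N(C)OC | starting material
8 | dilithium salt of the dianion of 6 (planar; one resonance form drawn) | [Li+].[Li+].COc1ccc(OC)c2c1[CH-][CH-]c1c(OC)ccc(OC)c1/C=C\2 | intermediate
9 | monoadduct: lithium N-methoxy-N-methyl hemiaminal alkoxide at C14 with benzylic lithium at C15 (configuration undefined) | [Li+].[Li+].COc1ccc(OC)c2c1C(C(C)([O-])N(C)OC)[CH-]c1c(OC)ccc(OC)c1/C=C\2 | intermediate
10 | dilithium bis(hemiaminal alkoxide), trans at C14/C15, racemic (one enantiomer drawn; hemiaminal carbons undefined) | [Li+].[Li+].CC([O-])(N(C)OC)[C@@H]1c2c(OC)ccc(OC)c2/C=C\c2c(OC)ccc(OC)c2[C@H]1C(C)([O-])N(C)OC | intermediate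
11 | rac-trans-5,6-diacetyl-1,4,7,10-tetramethoxy-5,6-dihydrodibenzo[a,e]cyclooctene ((5S,6S) form drawn) | CC(=O)[C@@H]1c2c(OC)ccc(OC)c2/C=C\c2c(OC)ccc(OC)c2[C@H]1C(C)=O | intermediate
12 | meso (5R,6S)-cis-5,6-diacetyl-1,4,7,10-tetramethoxy-5,6-dihydrodibenzo[a,e]cyclooctene | CC(=O)[C@@H]1c2c(OC)ccc(OC)c2/C=C\c2c(OC)ccc(OC)c2[C@@H]1C(C)=O | intermediate
13 | (5S,6S)-6-acetyl-5-[(1R)-1-hydroxyethyl]-1,4,7,10-tetramethoxy-5,6-dihydrodibenzo[a,e]cyclooctene | C[C@@H](O)[C@@H]1c2c(OC)ccc(OC)c2/C=C\c2c(OC)ccc(OC)c2[C@H]1C(C)=O | intermediate
14 | (5S,6S)-5,6-bis[(1R)-1-hydroxyethyl]-1,4,7,10-tetramethoxy-5,6-dihydrodibenzo[a,e]cyclooctene | C[C@@H](O)[C@@H]1c2c(OC)ccc(OC)c2/C=C\c2c(OC)ccc(OC)c2[C@H]1[C@@H](C)O | intermediate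
15 | iodo ether: O3–C4 pyran closed, iodine at C25 trans to O3, free (R)-carbinol at C27 | C[C@H]1O[C@H]2c3c(OC)ccc(OC)c3[C@@H]1[C@H]([C@@H](C)O)c1c(OC)ccc(OC)c1[C@@H]2I | intermediate
16 | C2-symmetric tetramethoxy dibenzo cage (2R,4S,14S,15S,25S,27R in target labels) | C[C@H]1O[C@H]2c3c(OC)ccc(OC)c3[C@@H]1[C@H]1c3c(OC)ccc(OC)c3[C@@H]2O[C@@H]1C | intermediate
17 | cage bis(p-benzoquinone) | C[C@H]1O[C@H]2C3=C(C(=O)C=CC3=O)[C@@H]1[C@H]1C3=C(C(=O)C=CC3=O)[C@@H]2O[C@@H]1C | intermediate
18 | cage bis(epoxyquinone), epoxides syn to the O–CH(CH3) bridge of their own pyran | C[C@H]1O[C@H]2C3=C(C(=O)[C@@H]4O[C@@H]4C3=O)[C@@H]1[C@H]1C3=C(C(=O)[C@H]4O[C@H]4C3=O)[C@@H]2O[C@@H]1C | intermediate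
19 | epoxytwinol A | C[C@H]1O[C@H]2C3=C(C(=O)[C@@H]4O[C@@H]4[C@H]3O)[C@@H]1[C@H]1C3=C([C@H](O)[C@H]4O[C@H]4C3=O)[C@@H]2O[C@@H]1C | target

## Step count and least certain steps

Total: 11 steps. Longest linear sequence: 11 steps (1 to 19); 7 enters in step 6.

Step 6 (key step, proposed new method). Most likely failure: proton transfer from the acetyl methyl group of 7 to the carbanion, or electron transfer to the N–O bond of 7, in place of acyl transfer. The dianion is a delocalised, basic and reducing species and an amide carbonyl is a weak electrophile. Fallback by known chemistry, from 6 back to 11: the dianion is generated as before and quenched with CO2, a carboxylation of a hydrocarbon dianion, to give rac-trans-1,4,7,10-tetramethoxy-5,6-dihydrodibenzo[a,e]cyclooctene-5,6-dicarboxylic acid F1. 1,1'-Carbonyldiimidazole and N,O-dimethylhydroxylamine hydrochloride convert it into the bis(N-methoxy-N-methylamide) F2, and MeMgBr in THF at 0 °C gives 11.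

Step 7. Most likely failure: incomplete stereochemical funnelling. Epimerisation at C14/C15 may be slow relative to reduction; the level of face selection is less secure on a methyl ketone whose larger substituent is a branched alkyl and not an aryl group; and the base may cause intramolecular aldol condensation of the 1,4-diketone. Fallback, from 11 back to 14: Corey–Bakshi–Shibata reduction with (S)-2-methyl-CBS-oxazaborolidine and BH3·SMe2 in THF at −20 °C. It sets both carbinols as (R) by the size difference of methyl and branched carbon, whatever the configuration of the ring carbons. The (5S,6S) half of 11 gives 14 and the (5R,6R) half gives the diastereomer (5R,6R)-5,6-bis[(1R)-1-hydroxyethyl]-1,4,7,10-tetramethoxy-5,6-dihydrodibenzo[a,e]cyclooctene F3. The two are separated by chromatography, and F3 is returned to 11 by Dess–Martin oxidation and DBU equilibration.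

Step 8. Most likely failure: loss of the C4 proton from the C25 benzylic cation (E1) instead of capture by O26, or iodination of the electron-rich rings once silver ion activates residual iodonium reagent. Fallback, from 14 back to 16: mCPBA with NaHCO3 in CH2Cl2 at 0 °C epoxidises C4=C25 (its two faces are equivalent by symmetry) to the epoxide F4. Catalytic camphorsulfonic acid in CH2Cl2 then opens the epoxide anti with the hydroxyl on the opposite face to give the C25 carbinol F5, and the same acid ionises this benzylic alcohol so that O26 closes the second ring to give 16.

Step 10. Most likely failure: poor facial selectivity, because the cage elements that distinguish the faces are four to five bonds from C9/C11 and C20/C22. Fallback, from 17 back to 18: the face is set by a reagent instead of the substrate. The Weitz–Scheffer epoxidation is run under chiral phase-transfer catalysis (N-benzylcinchonidinium chloride or its pseudoenantiomer N-benzylcinchoninium chloride, tert-butyl hydroperoxide, toluene/aq. NaOH, 0 °C). The catalyst enantiomer is chosen to reinforce the cage, and the same absolute sense is needed on both rings by C2 symmetry. No new compound is involved.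

Step 11. Most likely failure: wrong site selectivity (hydride at C7/C23), wrong face, or reduction of both carbonyls of a ring, since the two carbonyls of each ring differ only through the cage. Fallback, from 16 back to 19, by the quinone monoketal sequence:
- Anodic oxidation of 16 (graphite anode, KOH, MeOH, 0 °C) gives the bis(quinone bisketal) F6.
- Dilute aqueous acetic acid in acetone should hydrolyse the ketals at C12 and C18 first. Their ionisation places charge on C6 and C16, away from the carbons that bear the electron-withdrawing O3 and O26. This gives the bis(dienone monoketal) F7.
- H2O2/NaHCO3 epoxidises C9=C11 and C20=C22 to give F8.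
- i-Bu2AlH at −78 °C reduces the only carbonyl of each ring to give the bis(epoxy carbinol ketal) F9.
- Pyridinium p-toluenesulfonate in wet acetone frees C7=O and C23=O to give 19.

## Further compounds

F1 | step 6 | rac-trans-1,4,7,10-tetramethoxy-5,6-dihydrodibenzo[a,e]cyclooctene-5,6-dicarboxylic acid | OC(=O)[C@@H]1c2c(OC)ccc(OC)c2/C=C\c2c(OC)ccc(OC)c2[C@H]1C(=O)O
F2 | step 6 | rac-trans-5,6-bis(N-methoxy-N-methylcarbamoyl)-1,4,7,10-tetramethoxy-5,6-dihydrodibenzo[a,e]cyclooctene | CON(C)C(=O)[C@@H]1c2c(OC)ccc(OC)c2/C=C\c2c(OC)ccc(OC)c2[C@H]1C(=O)N(C)OC
F3 | step 7 | (5R,6R)-5,6-bis[(1R)-1-hydroxyethyl]-1,4,7,10-tetramethoxy-5,6-dihydrodibenzo[a,e]cyclooctene | C[C@@H](O)[C@H]1c2c(OC)ccc(OC)c2/C=C\c2c(OC)ccc(OC)c2[C@@H]1[C@@H](C)O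
F4 | step 8 | cis-11,12-epoxide of 14 | C[C@@H](O)[C@@H]1c2c(OC)ccc(OC)c2[C@H]3O[C@H]3c2c(OC)ccc(OC)c2[C@H]1[C@@H](C)O
F5 | step 8 | hydroxy ether: O3–C4 pyran closed, hydroxyl at C25 trans to O3, free (R)-carbinol at C27 | C[C@H]1O[C@H]2c3c(OC)ccc(OC)c3[C@@H]1[C@H]([C@@H](C)O)c1c(OC)ccc(OC)c1[C@@H]2O
F0 | step 10 | none | none
F6 | step 11 | cage bis(quinone bisketal) (dimethyl ketals at C7, C12, C18 and C23) | C[C@H]1O[C@H]2C3=C(C(OC)(OC)C=CC3(OC)OC)[C@@H]1[C@H]1C3=C(C(OC)(OC)C=CC3(OC)OC)[C@@H]2O[C@@H]1C
F7 | step 11 | cage bis(dienone monoketal) (carbonyls at C12 and C18, dimethyl ketals at C7 and C23) | C[C@H]1O[C@H]2C3=C(C(OC)(OC)C=CC3=O)[C@@H]1[C@H]1C3=C(C(=O)C=CC3(OC)OC)[C@@H]2O[C@@H]1C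
F8 | step 11 | cage bis(epoxy enone monoketal) | C[C@H]1O[C@H]2C3=C(C(OC)(OC)[C@@H]4O[C@@H]4C3=O)[C@@H]1[C@H]1C3=C(C(=O)[C@H]4O[C@H]4C3(OC)OC)[C@@H]2O[C@@H]1C
F9 | step 11 | cage bis(epoxy carbinol ketal) | C[C@H]1O[C@H]2C3=C(C(OC)(OC)[C@@H]4O[C@@H]4[C@H]3O)[C@@H]1[C@H]1C3=C([C@H](O)[C@H]4O[C@H]4C3(OC)OC)[C@@H]2O[C@@H]1C
A1 | alternative 1 | oxygen-free dibenzo cage (two 3-methylisochroman units joined C1–C1' and C4–C4') | C[C@H]1O[C@H]2c3ccccc3[C@@H]1[C@H]1c3ccccc3[C@@H]2O[C@@H]1C
A2 | alternative 1 | bis(arene oxide) of the cage (epoxides at C9/C11 and C20/C22) | C[C@H]1O[C@H]2C3C(=C[C@@H]4O[C@@H]4C=3)[C@@H]1[C@H]1C3C(=C[C@H]4O[C@H]4C=3)[C@@H]2O[C@@H]1C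
A3 | alternative 1 | bis(anti-epoxy endoperoxide) of the cage | C[C@H]1O[C@H]2C3=C([C@H]4OO[C@@H]3[C@H]5O[C@@H]45)[C@@H]1[C@H]1C3=C([C@@H]4OO[C@H]3[C@@H]5O[C@H]45)[C@@H]2O[C@@H]1C
A4 | alternative 2 | (1S,1'S)-8,8'-dimethoxy-1,1'-bi(isochroman)-3,3'-dione | O=C1Cc2cccc(OC)c2[C@H](O1)[C@H]1OC(=O)Cc2cccc(OC)c21
A5 | alternative 2 | C2-symmetric dibenzo cage bis-lactone | O=C1O[C@H]2c3c(cccc3OC)[C@@H]1[C@H]1c3c(c(OC)ccc3)[C@@H]2OC1=O
A6 | alternative 3 | dibenzo[a,e]cyclooctatetraene | c1ccc2c(c1)/C=C\c1ccccc1/C=C\2
A7 | alternative 3 | C2-symmetric bis(cis-dihydrodiol) of the cage | C[C@H]1O[C@H]2C3=C([C@H](O)[C@H](O)C=C3)[C@@H]1[C@H]1C3=C(C=C[C@@H](O)[C@H]3O)[C@@H]2O[C@@H]1C
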